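**Retrosynthetic overview**

1. The target is ring C (cyclopentenone; C1′ carbinol with CO2Me, C2′ =CH, C3′ C–OMe, C4′ C=O, C5′ CH) joined through CH2 to C2 of a trans-decalin (rings A and B, naphthalene numbering). The C5′–CH2 bond is cut last: aldol condensation of ring C ketone 31 with decalin aldehyde 21, then hydroxyl-steered reduction of the C5′ alkylidene.
2. Decalin 21: the C1 methyl comes from methylenation and hydrogenation of a C1 ketone; quaternary C2 from hydroxymethylation and conjugate reduction–methylation of ring B enone 13; ring B from Wacker oxidation and aldol closure onto ring A.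
3. The strategy rests on the adjacent pair C8a–H / C4a–CH3 at the ring A/B fusion, trans to each other, with C4a quaternary. This is the pattern left by anti β-vinylation and α-alkylation of 2-methylcyclohex-2-enone, whose carbonyl becomes C5 and then the C5(Me)=C6 alkene.
4. Ring C ketone 31: catalytic asymmetric aldol of acetone with a styryl α-keto ester (sets C1′), ozonolysis, cyclising aldol, α-iodination and copper-catalysed methoxylation.
5. Order of rings: ring A is bought (1), ring B closes in step 7, ring C closes in step 18 on its own branch, and the halves are joined in step 21.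

Key step: step 1

Assumption: the ligand enantiomer in step 1 is the one that delivers the drawn configuration, and the sense of induction of the cinchona amine in step 15 is as stated; if the latter proves opposite, the pseudoenantiomeric amine is used.

**Route**

Step 1
Reactants: 1 2-methylcyclohex-2-en-1-one; 2 vinylmagnesium bromide; 3 tert-butyl bromoacetate
Product: 5 tert-butyl 2-[(1S,6S)-6-ethenyl-1-methyl-2-oxocyclohexyl]acetate (vinyl and CH2CO2tBu trans), via magnesium enolate 4 (not isolated)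
Conditions: CuBr·SMe2 (5 mol %), O,O′-(1,1′-binaphthyl-2,2′-diyl) N,N-bis(1-phenylethyl)phosphoramidite (6 mol %, the diastereomer with the axis unlike both stereocentres, of the appropriate handedness to give 5), 2-MeTHF, −78 °C, slow addition of 2; then 3, DMPU, −78 → −20 °C
Reagents that add atoms: none
Why: Copper-catalysed asymmetric conjugate addition of a Grignard reagent with alkylation of the enolate in the same flask: transmetalation gives a ligand-bound monovalent copper–vinyl species, which adds to C3 of the enone (C8a of the decalin) through a π-complex and a trivalent copper β-adduct, and reductive elimination leaves the regiodefined magnesium enolate 4. The closest known reaction type is the copper/phosphoramidite-catalysed addition of Grignard reagents to 2-methylcyclohex-2-enone with trapping of the magnesium enolate by reactive alkyl halides. No ring closes; the two skeletal bonds formed are C8a–C1 and C4a–C4. C8a is set by the chiral ligand on copper, and C4a by the substrate, because the bromoacetate reaches the tetrasubstituted enolate carbon anti to the neighbouring vinyl group, which gives the trans relationship. The step needs 1,4- over 1,2-addition (copper catalysis, slow addition at −78 °C) and a single C-alkylation at the quaternary carbon (regiodefined enolate, DMPU activation, and a tert-butyl ester that resists Claisen attack).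

Step 2
Reactants: 5 tert-butyl 2-[(1S,6S)-6-ethenyl-1-methyl-2-oxocyclohexyl]acetate
Product: 7 tert-butyl 2-[(1S,6S)-6-ethenyl-1-methyl-2-(trifluoromethylsulfonyloxy)cyclohex-2-en-1-yl]acetate, via potassium enolate 6 (not isolated)
Conditions: KN(SiMe3)2, THF, −78 °C; then PhNTf2, −78 → 0 °C
Reagents that add atoms: N-phenylbis(trifluoromethanesulfonimide), O=S(=O)(N(c1ccccc1)S(=O)(=O)C(F)(F)F)C(F)(F)F
Why: Enol triflate formation: the ketone can be deprotonated only at C6 (C4a is quaternary) and faster than the tert-butyl ester, and the enolate is O-sulfonylated.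

Step 3
Reactants: 7 tert-butyl 2-[(1S,6S)-6-ethenyl-1-methyl-2-(trifluoromethylsulfonyloxy)cyclohex-2-en-1-yl]acetate
Product: 8 tert-butyl 2-[(1S,6S)-6-ethenyl-1,2-dimethylcyclohex-2-en-1-yl]acetate
Conditions: MeMgBr, Fe(acac)3 (5 mol %), THF/NMP, −30 → 0 °C
Reagents that add atoms: methylmagnesium bromide, C[Mg]Br
Why: Iron-catalysed Kumada-type cross-coupling of the alkenyl triflate is fast at low temperature, where the tert-butyl ester and the vinyl group are left alone, and gives the C5(Me)=C6 alkene.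

Step 4
Reactants: 8 tert-butyl 2-[(1S,6S)-6-ethenyl-1,2-dimethylcyclohex-2-en-1-yl]acetate
Product: 9 tert-butyl 2-[(1S,6R)-6-acetyl-1,2-dimethylcyclohex-2-en-1-yl]acetate
Conditions: PdCl2 (10 mol %), CuCl, O2 (1 atm), DMF/H2O (7:1), rt
Reagents that add atoms: water, O
Why: Tsuji–Wacker oxidation: Markovnikov hydroxypalladation of the monosubstituted vinyl group gives the methyl ketone (C1 and C2), while the trisubstituted C5=C6 alkene and the ester do not react.

Step 5
Reactants: 9 tert-butyl 2-[(1S,6R)-6-acetyl-1,2-dimethylcyclohex-2-en-1-yl]acetate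
Product: 10 2-[(1S,6R)-6-(1-hydroxyethyl)-1,2-dimethylcyclohex-2-en-1-yl]ethan-1-ol (carbinol epimers)
Conditions: LiAlH4, THF, 0 °C → rt
Reagents that add atoms: none
Why: Hydride reduction of ester and ketone together to the diol avoids having to reduce the ester selectively in the presence of the ketone; the carbinol configuration is irrelevant.

Step 6
Reactants: 10 2-[(1S,6R)-6-(1-hydroxyethyl)-1,2-dimethylcyclohex-2-en-1-yl]ethan-1-ol
Product: 11 2-[(1S,6R)-6-acetyl-1,2-dimethylcyclohex-2-en-1-yl]acetaldehyde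
Conditions: Dess–Martin periodinane (2.5 equiv), NaHCO3, CH2Cl2, rt
Reagents that add atoms: none
Why: Dess–Martin oxidation of both alcohols under neutral conditions gives the 1,5-keto aldehyde without touching the alkene.

Step 7
Reactants: 11 2-[(1S,6R)-6-acetyl-1,2-dimethylcyclohex-2-en-1-yl]acetaldehyde
Product: 13 (4aS,8aR)-4a,5-dimethyl-4a,7,8,8a-tetrahydronaphthalen-1(4H)-one (trans-fused), via aldol 12 (not isolated)
Conditions: KOH, MeOH, 0 °C → rt
Reagents that add atoms: none
Why: Intramolecular aldol condensation closes ring B, since only the methyl-ketone enolate (C2) attacking the aldehyde (C3) gives a six-membered ring; E1cB dehydration gives the enone, and the base keeps the epimerisable C8a at the more stable trans fusion set in step 1.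

Step 8
Reactants: 13 (4aS,8aR)-4a,5-dimethyl-4a,7,8,8a-tetrahydronaphthalen-1(4H)-one
Product: 14 (4aS,8aR)-2-(hydroxymethyl)-4a,5-dimethyl-4a,7,8,8a-tetrahydronaphthalen-1(4H)-one
Conditions: aq. CH2O (37 %), imidazole, THF/H2O, rt
Reagents that add atoms: formaldehyde, C=O
Why: Morita–Baylis–Hillman reaction: imidazole adds reversibly to the unsubstituted C3, the enolate adds to formaldehyde at C2 and the catalyst is expelled.

Step 9
Reactants: 14 (4aS,8aR)-2-(hydroxymethyl)-4a,5-dimethyl-4a,7,8,8a-tetrahydronaphthalen-1(4H)-one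
Product: 15 (4aS,8aR)-2-{[(tert-butyldimethylsilyl)oxy]methyl}-4a,5-dimethyl-4a,7,8,8a-tetrahydronaphthalen-1(4H)-one
Conditions: TBSCl, imidazole, DMF, rt
Reagents that add atoms: tert-butyldimethylsilyl chloride, CC(C)(C)[Si](C)(C)Cl
Why: Silylation of the primary alcohol protects it from the hydride, base and alkylating agent of steps 10 and 11.

Step 10
Reactants: 15 (4aS,8aR)-2-{[(tert-butyldimethylsilyl)oxy]methyl}-4a,5-dimethyl-4a,7,8,8a-tetrahydronaphthalen-1(4H)-one
Product: 17 (2R,4aS,8aR)-2-{[(tert-butyldimethylsilyl)oxy]methyl}-2,4a,5-trimethyl-3,4,4a,7,8,8a-hexahydronaphthalen-1(2H)-one (C2 methyl α, CH2OTBS β), via potassium enolate 16 (not isolated)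
Conditions: KBH(s-Bu)3, THF, −78 °C; then MeI, DMPU, −78 → −20 °C
Reagents that add atoms: iodomethane, CI
Why: Conjugate reduction–enolate alkylation: hydride adds to the unsubstituted β-carbon C3 of the cyclohexenone, and the C1–C2 enolate is methylated at C2 along the axial trajectory on the α-face, anti to the angular C4a methyl, so the new methyl is α (axial) and CH2OTBS is β (equatorial).

Step 11
Reactants: 17 (2R,4aS,8aR)-2-{[(tert-butyldimethylsilyl)oxy]methyl}-2,4a,5-trimethyl-3,4,4a,7,8,8a-hexahydronaphthalen-1(2H)-one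
Product: 18 tert-butyldimethyl{[(2S,4aS,8aS)-2,4a,5-trimethyl-1-methylidene-1,2,3,4,4a,7,8,8a-octahydronaphthalen-2-yl]methoxy}silane
Conditions: Ph3PCH3Br, KOtBu, toluene, 90 °C
Reagents that add atoms: methylenetriphenylphosphorane (made in the flask from methyltriphenylphosphonium bromide and KOtBu), C=P(c1ccccc1)(c1ccccc1)c1ccccc1
Why: Wittig methylenation with excess salt-free ylide in hot toluene is the standard answer to a hindered ketone; C2 is quaternary, so the silyloxy group cannot be eliminated, and C8a, if enolised, returns to the trans fusion.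

Step 12
Reactants: 18 tert-butyldimethyl{[(2S,4aS,8aS)-2,4a,5-trimethyl-1-methylidene-1,2,3,4,4a,7,8,8a-octahydronaphthalen-2-yl]methoxy}silane
Product: 19 tert-butyldimethyl{[(1R,2S,4aS,8aS)-1,2,4a,5-tetramethyl-1,2,3,4,4a,7,8,8a-octahydronaphthalen-2-yl]methoxy}silane (C1 methyl β, cis to the C4a methyl)
Conditions: H2 (1 atm), PtO2, EtOAc, rt, stopped after one equivalent
Reagents that add atoms: none
Why: Heterogeneous hydrogenation should take the 1,1-disubstituted exocyclic alkene before the trisubstituted C5=C6 alkene (platinum also limits double-bond migration); the β-face of C1 lies under the syn-axial C4a methyl, so hydrogen should add from the α-face and leave the C1 methyl β, as when 6-methylene steroids give 6β-methyl compounds.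

Step 13
Reactants: 19 tert-butyldimethyl{[(1R,2S,4aS,8aS)-1,2,4a,5-tetramethyl-1,2,3,4,4a,7,8,8a-octahydronaphthalen-2-yl]methoxy}silane
Product: 20 [(1R,2S,4aS,8aS)-1,2,4a,5-tetramethyl-1,2,3,4,4a,7,8,8a-octahydronaphthalen-2-yl]methanol
Conditions: Bu4NF, THF, rt
Reagents that add atoms: none
Why: Fluoride cleavage of the silyl ether; nothing else in the molecule is sensitive to it.

Step 14
Reactants: 20 [(1R,2S,4aS,8aS)-1,2,4a,5-tetramethyl-1,2,3,4,4a,7,8,8a-octahydronaphthalen-2-yl]methanol
Product: 21 (1R,2S,4aS,8aS)-1,2,4a,5-tetramethyl-1,2,3,4,4a,7,8,8a-octahydronaphthalene-2-carbaldehyde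
Conditions: Dess–Martin periodinane, NaHCO3, CH2Cl2, rt
Reagents that add atoms: none
Why: Dess–Martin oxidation gives the neopentyl aldehyde, which has no α-hydrogen and so cannot epimerise or self-condense.

Step 15
Reactants: 22 acetone; 23 methyl (E)-2-oxo-4-phenylbut-3-enoate
Product: 24 methyl (2R,3E)-2-hydroxy-2-(2-oxopropyl)-4-phenylbut-3-enoate
Conditions: 9-amino-9-deoxy-epi-quinine (10 mol %), 4-nitrobenzoic acid (20 mol %), acetone as solvent, rt
Reagents that add atoms: none
Why: Primary-amine (enamine) catalysed direct asymmetric aldol reaction of acetone with a β,γ-unsaturated α-keto ester: the enamine adds 1,2 to the activated ketone, which is held by hydrogen bonding to the protonated quinuclidine, so the catalyst sets the tertiary carbinol (later C1′).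

Step 16
Reactants: 24 methyl (2R,3E)-2-hydroxy-2-(2-oxopropyl)-4-phenylbut-3-enoate
Product: 25 methyl (2R,3E)-2-[(tert-butyldimethylsilyl)oxy]-2-(2-oxopropyl)-4-phenylbut-3-enoate
Conditions: TBSOTf, 2,6-lutidine, CH2Cl2, 0 °C → rt
Reagents that add atoms: tert-butyldimethylsilyl trifluoromethanesulfonate, CC(C)(C)[Si](C)(C)OS(=O)(=O)C(F)(F)F
Why: Silylation of the tertiary alcohol with the silyl triflate blocks retro-aldol cleavage and α-ketol shifts in every later basic or acidic step.

Step 17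
Reactants: 25 methyl (2R,3E)-2-[(tert-butyldimethylsilyl)oxy]-2-(2-oxopropyl)-4-phenylbut-3-enoate
Product: 27 methyl (2R)-2-[(tert-butyldimethylsilyl)oxy]-2-formyl-4-oxopentanoate, via ozonide 26 (not isolated)
Conditions: O3, CH2Cl2, −78 °C; then Me2S, −78 °C → rt
Reagents that add atoms: ozone, [O-][O+]=O
Why: Ozonolysis with reductive work-up cleaves the styryl alkene and leaves the aldehyde carbon (C2′) on the quaternary centre.

Step 18
Reactants: 27 methyl (2R)-2-[(tert-butyldimethylsilyl)oxy]-2-formyl-4-oxopentanoate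
Product: 29 methyl (1R)-1-[(tert-butyldimethylsilyl)oxy]-4-oxocyclopent-2-ene-1-carboxylate, via aldol 28 (not isolated)
Conditions: dibenzylammonium trifluoroacetate (20 mol %), benzene, 50 °C
Reagents that add atoms: none
Why: Intramolecular aldol condensation of a 1,4-keto aldehyde under mild ammonium catalysis closes ring C, since only the methyl group (C3′) can form a five-membered ring with the aldehyde (C2′); C1′ is not touched.

Step 19
Reactants: 29 methyl (1R)-1-[(tert-butyldimethylsilyl)oxy]-4-oxocyclopent-2-ene-1-carboxylate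
Product: 30 methyl (1R)-1-[(tert-butyldimethylsilyl)oxy]-3-iodo-4-oxocyclopent-2-ene-1-carboxylate
Conditions: I2, pyridine, DMAP (cat.), CH2Cl2, rt
Reagents that add atoms: iodine, II
Why: α-Iodination of the enone by a Baylis–Hillman-type sequence (conjugate addition of the amine, iodination of the enolate, loss of the amine).

Step 20
Reactants: 30 methyl (1R)-1-[(tert-butyldimethylsilyl)oxy]-3-iodo-4-oxocyclopent-2-ene-1-carboxylate
Product: 31 methyl (1R)-1-[(tert-butyldimethylsilyl)oxy]-3-methoxy-4-oxocyclopent-2-ene-1-carboxylate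
Conditions: CuI (10 mol %), 3,4,7,8-tetramethyl-1,10-phenanthroline (20 mol %), Cs2CO3, MeOH/toluene, 80 °C
Reagents that add atoms: methanol, CO
Why: Copper-catalysed Ullmann-type C–O coupling of a vinyl iodide with an alcohol places the methoxy group on C3′ without passing through the symmetric 1,2-dione, which would racemise C1′.

Step 21
Reactants: 31 methyl (1R)-1-[(tert-butyldimethylsilyl)oxy]-3-methoxy-4-oxocyclopent-2-ene-1-carboxylate; 21 (1R,2S,4aS,8aS)-1,2,4a,5-tetramethyl-1,2,3,4,4a,7,8,8a-octahydronaphthalene-2-carbaldehyde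
Product: 33 methyl (1S)-1-[(tert-butyldimethylsilyl)oxy]-5-{hydroxy[(1R,2S,4aS,8aS)-1,2,4a,5-tetramethyl-1,2,3,4,4a,7,8,8a-octahydronaphthalen-2-yl]methyl}-3-methoxy-4-oxocyclopent-2-ene-1-carboxylate (mixture at C5′ and at the carbinol carbon), via lithium enolate 32 (not isolated)
Conditions: LiN(i-Pr)2, THF, −78 °C; then 21, −78 °C; aq. NH4Cl at −78 °C
Reagents that add atoms: none
Why: Crossed aldol addition: 31 can be deprotonated only at C5′ and the aldehyde cannot enolise, as in aldol reactions of 4,4-disubstituted cyclopentenone enolates; the two new stereocentres need no control because they are removed in step 22, and the cold quench limits retro-aldol and lactonisation onto the ester.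

Step 22
Reactants: 33 methyl (1S)-1-[(tert-butyldimethylsilyl)oxy]-5-{hydroxy[(1R,2S,4aS,8aS)-1,2,4a,5-tetramethyl-1,2,3,4,4a,7,8,8a-octahydronaphthalen-2-yl]methyl}-3-methoxy-4-oxocyclopent-2-ene-1-carboxylate
Product: 35 methyl (1S)-1-[(tert-butyldimethylsilyl)oxy]-3-methoxy-4-oxo-5-{[(1R,2S,4aS,8aS)-1,2,4a,5-tetramethyl-1,2,3,4,4a,7,8,8a-octahydronaphthalen-2-yl]methylidene}cyclopent-2-ene-1-carboxylate (alkene geometry not controlled; both isomers serve), via mesylate 34 (not isolated)
Conditions: MsCl, Et3N, CH2Cl2, 0 °C; then DBU, rt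
Reagents that add atoms: none
Why: Mesylation and E1cB elimination of the β-mesyloxy ketone give the cross-conjugated dienone.

Step 23
Reactants: 35 methyl (1S)-1-[(tert-butyldimethylsilyl)oxy]-3-methoxy-4-oxo-5-{[(1R,2S,4aS,8aS)-1,2,4a,5-tetramethyl-1,2,3,4,4a,7,8,8a-octahydronaphthalen-2-yl]methylidene}cyclopent-2-ene-1-carboxylate
Product: 36 methyl (1S)-1-hydroxy-3-methoxy-4-oxo-5-{[(1R,2S,4aS,8aS)-1,2,4a,5-tetramethyl-1,2,3,4,4a,7,8,8a-octahydronaphthalen-2-yl]methylidene}cyclopent-2-ene-1-carboxylate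
Conditions: HF·pyridine, pyridine/THF, 0 °C → rt
Reagents that add atoms: none
Why: Buffered HF cleaves the tertiary silyl ether without base; the dienone cannot undergo retro-aldol (C5′ is sp2), and the free hydroxyl is needed to steer step 24.

Step 24
Reactants: 36 methyl (1S)-1-hydroxy-3-methoxy-4-oxo-5-{[(1R,2S,4aS,8aS)-1,2,4a,5-tetramethyl-1,2,3,4,4a,7,8,8a-octahydronaphthalen-2-yl]methylidene}cyclopent-2-ene-1-carboxylate
Product: 37 Dysidenone A, methyl (1S,5R)-1-hydroxy-3-methoxy-4-oxo-5-{[(1R,2R,4aS,8aS)-1,2,4a,5-tetramethyl-1,2,3,4,4a,7,8,8a-octahydronaphthalen-2-yl]methyl}cyclopent-2-ene-1-carboxylate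
Conditions: [(Ph3P)CuH]6, benzene/THF, degassed H2O (2 equiv), rt; neutral work-up
Reagents that add atoms: none
Why: Copper hydride conjugate reduction: hydride should add to the exocyclic β-carbon of the ordinary enone and not to C2′ of the α-methoxy enone (deactivated by the methoxy donor and shielded by quaternary C1′), and the copper enolate should be protonated at C5′ under kinetic control from the face of the small hydroxyl group, anti to CO2Me, which puts C5′–H cis to OH (5′R).

**Compound list**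

1 | 2-methylcyclohex-2-en-1-one | CC1=CCCCC1=O | starting material
2 | vinylmagnesium bromide | C=C[Mg]Br | starting material
3 | tert-butyl bromoacetate | CC(C)(C)OC(=O)CBr | starting material
4 | bromomagnesium (3S)-3-ethenyl-2-methylcyclohex-1-en-1-olate | CC1=C(O[Mg]Br)CCC[C@H]1C=C | intermediate
5 | tert-butyl 2-[(1S,6S)-6-ethenyl-1-methyl-2-oxocyclohexyl]acetate | CC(C)(C)OC(=O)C[C@]1(C)C(=O)CCC[C@H]1C=C | intermediate
6 | potassium (5S,6S)-6-(2-tert-butoxy-2-oxoethyl)-5-ethenyl-6-methylcyclohex-1-en-1-olate | CC(C)(C)OC(=O)C[C@]1(C)C(O[K])=CCC[C@H]1C=C | intermediate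
7 | tert-butyl 2-[(1S,6S)-6-ethenyl-1-methyl-2-(trifluoromethylsulfonyloxy)cyclohex-2-en-1-yl]acetate | CC(C)(C)OC(=O)C[C@]1(C)C(OS(=O)(=O)C(F)(F)F)=CCC[C@H]1C=C | intermediate
8 | tert-butyl 2-[(1S,6S)-6-ethenyl-1,2-dimethylcyclohex-2-en-1-yl]acetate | CC(C)(C)OC(=O)C[C@]1(C)C(C)=CCC[C@H]1C=C | intermediate
9 | tert-butyl 2-[(1S,6R)-6-acetyl-1,2-dimethylcyclohex-2-en-1-yl]acetate | CC(C)(C)OC(=O)C[C@]1(C)C(C)=CCC[C@H]1C(C)=O | intermediate
10 | 2-[(1S,6R)-6-(1-hydroxyethyl)-1,2-dimethylcyclohex-2-en-1-yl]ethan-1-ol | OCC[C@]1(C)C(C)=CCC[C@H]1C(C)O | intermediate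
11 | 2-[(1S,6R)-6-acetyl-1,2-dimethylcyclohex-2-en-1-yl]acetaldehyde | O=CC[C@]1(C)C(C)=CCC[C@H]1C(C)=O | intermediate
12 | (4aS,8aR)-3-hydroxy-4a,5-dimethyl-3,4,4a,7,8,8a-hexahydronaphthalen-1(2H)-one (C3 epimers) | O=C1CC(O)C[C@]2(C)C(C)=CCC[C@H]21 | intermediate
13 | (4aS,8aR)-4a,5-dimethyl-4a,7,8,8a-tetrahydronaphthalen-1(4H)-one | O=C1C=CC[C@]2(C)C(C)=CCC[C@H]21 | intermediate
14 | (4aS,8aR)-2-(hydroxymethyl)-4a,5-dimethyl-4a,7,8,8a-tetrahydronaphthalen-1(4H)-one | O=C1C(CO)=CC[C@]2(C)C(C)=CCC[C@H]21 | intermediate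
15 | (4aS,8aR)-2-{[(tert-butyldimethylsilyl)oxy]methyl}-4a,5-dimethyl-4a,7,8,8a-tetrahydronaphthalen-1(4H)-one | O=C1C(CO[Si](C)(C)C(C)(C)C)=CC[C@]2(C)C(C)=CCC[C@H]21 | intermediate
16 | potassium (4aS,8aR)-2-{[(tert-butyldimethylsilyl)oxy]methyl}-4a,5-dimethyl-3,4,4a,7,8,8a-hexahydronaphthalen-1-olate | [K]OC1=C(CO[Si](C)(C)C(C)(C)C)CC[C@]2(C)C(C)=CCC[C@H]21 | intermediate
17 | (2R,4aS,8aR)-2-{[(tert-butyldimethylsilyl)oxy]methyl}-2,4a,5-trimethyl-3,4,4a,7,8,8a-hexahydronaphthalen-1(2H)-one | CC(C)(C)[Si](C)(C)OC[C@@]1(C)CC[C@]2(C)C(C)=CCC[C@H]2C1=O | intermediate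
18 | tert-butyldimethyl{[(2S,4aS,8aS)-2,4a,5-trimethyl-1-methylidene-1,2,3,4,4a,7,8,8a-octahydronaphthalen-2-yl]methoxy}silane | CC(C)(C)[Si](C)(C)OC[C@@]1(C)CC[C@]2(C)C(C)=CCC[C@H]2C1=C | intermediate
19 | tert-butyldimethyl{[(1R,2S,4aS,8aS)-1,2,4a,5-tetramethyl-1,2,3,4,4a,7,8,8a-octahydronaphthalen-2-yl]methoxy}silane | CC(C)(C)[Si](C)(C)OC[C@@]1(C)CC[C@]2(C)C(C)=CCC[C@H]2[C@H]1C | intermediate
20 | [(1R,2S,4aS,8aS)-1,2,4a,5-tetramethyl-1,2,3,4,4a,7,8,8a-octahydronaphthalen-2-yl]methanol | OC[C@@]1(C)CC[C@]2(C)C(C)=CCC[C@H]2[C@H]1C | intermediate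
21 | (1R,2S,4aS,8aS)-1,2,4a,5-tetramethyl-1,2,3,4,4a,7,8,8a-octahydronaphthalene-2-carbaldehyde | O=C[C@@]1(C)CC[C@]2(C)C(C)=CCC[C@H]2[C@H]1C | intermediate
22 | acetone | CC(C)=O | starting material
23 | methyl (E)-2-oxo-4-phenylbut-3-enoate | COC(=O)C(=O)/C=C/c1ccccc1 | starting material
24 | methyl (2R,3E)-2-hydroxy-2-(2-oxopropyl)-4-phenylbut-3-enoate | COC(=O)[C@](O)(/C=C/c1ccccc1)CC(C)=O | intermediate
25 | methyl (2R,3E)-2-[(tert-butyldimethylsilyl)oxy]-2-(2-oxopropyl)-4-phenylbut-3-enoate | COC(=O)[C@](O[Si](C)(C)C(C)(C)C)(/C=C/c1ccccc1)CC(C)=O | intermediate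
26 | methyl (2R)-2-[(tert-butyldimethylsilyl)oxy]-4-oxo-2-(5-phenyl-1,2,4-trioxolan-3-yl)pentanoate (ozonide, ring epimers) | COC(=O)[C@](O[Si](C)(C)C(C)(C)C)(C1OOC(O1)c1ccccc1)CC(C)=O | intermediate
27 | methyl (2R)-2-[(tert-butyldimethylsilyl)oxy]-2-formyl-4-oxopentanoate | COC(=O)[C@](O[Si](C)(C)C(C)(C)C)(C=O)CC(C)=O | intermediate
28 | methyl (1R)-1-[(tert-butyldimethylsilyl)oxy]-2-hydroxy-4-oxocyclopentane-1-carboxylate (C2 epimers) | COC(=O)[C@]1(O[Si](C)(C)C(C)(C)C)C(O)CC(=O)C1 | intermediate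
29 | methyl (1R)-1-[(tert-butyldimethylsilyl)oxy]-4-oxocyclopent-2-ene-1-carboxylate | COC(=O)[C@]1(O[Si](C)(C)C(C)(C)C)C=CC(=O)C1 | intermediate
30 | methyl (1R)-1-[(tert-butyldimethylsilyl)oxy]-3-iodo-4-oxocyclopent-2-ene-1-carboxylate | COC(=O)[C@]1(O[Si](C)(C)C(C)(C)C)C=C(I)C(=O)C1 | intermediate
31 | methyl (1R)-1-[(tert-butyldimethylsilyl)oxy]-3-methoxy-4-oxocyclopent-2-ene-1-carboxylate | COC(=O)[C@]1(O[Si](C)(C)C(C)(C)C)C=C(OC)C(=O)C1 | intermediate
32 | lithium enolate of 31, methyl 1-[(tert-butyldimethylsilyl)oxy]-4-(lithiooxy)-3-methoxycyclopenta-2,4-diene-1-carboxylate (C1 as in 31) | COC(=O)[C@]1(O[Si](C)(C)C(C)(C)C)C=C(OC)C(O[Li])=C1 | intermediate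
33 | methyl (1S)-1-[(tert-butyldimethylsilyl)oxy]-5-{hydroxy[(1R,2S,4aS,8aS)-1,2,4a,5-tetramethyl-1,2,3,4,4a,7,8,8a-octahydronaphthalen-2-yl]methyl}-3-methoxy-4-oxocyclopent-2-ene-1-carboxylate | COC(=O)[C@]1(O[Si](C)(C)C(C)(C)C)C=C(OC)C(=O)C1C(O)[C@@]1(C)CC[C@]2(C)C(C)=CCC[C@H]2[C@H]1C | intermediate
34 | methanesulfonate of 33 | COC(=O)[C@]1(O[Si](C)(C)C(C)(C)C)C=C(OC)C(=O)C1C(OS(C)(=O)=O)[C@@]1(C)CC[C@]2(C)C(C)=CCC[C@H]2[C@H]1C | intermediate
35 | methyl (1S)-1-[(tert-butyldimethylsilyl)oxy]-3-methoxy-4-oxo-5-{[(1R,2S,4aS,8aS)-1,2,4a,5-tetramethyl-1,2,3,4,4a,7,8,8a-octahydronaphthalen-2-yl]methylidene}cyclopent-2-ene-1-carboxylate | COC(=O)[C@]1(O[Si](C)(C)C(C)(C)C)C=C(OC)C(=O)C1=C[C@@]1(C)CC[C@]2(C)C(C)=CCC[C@H]2[C@H]1C | intermediate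
36 | methyl (1S)-1-hydroxy-3-methoxy-4-oxo-5-{[(1R,2S,4aS,8aS)-1,2,4a,5-tetramethyl-1,2,3,4,4a,7,8,8a-octahydronaphthalen-2-yl]methylidene}cyclopent-2-ene-1-carboxylate | COC(=O)[C@]1(O)C=C(OC)C(=O)C1=C[C@@]1(C)CC[C@]2(C)C(C)=CCC[C@H]2[C@H]1C | intermediate
37 | Dysidenone A, methyl (1S,5R)-1-hydroxy-3-methoxy-4-oxo-5-{[(1R,2R,4aS,8aS)-1,2,4a,5-tetramethyl-1,2,3,4,4a,7,8,8a-octahydronaphthalen-2-yl]methyl}cyclopent-2-ene-1-carboxylate | COC(=O)[C@]1(O)C=C(OC)C(=O)[C@@H]1C[C@@]1(C)CC[C@]2(C)C(C)=CCC[C@H]2[C@H]1C | target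

**Step count**

Total: 24 steps. Longest linear sequence: 18 steps (steps 1–14, then 21–24); the ring C branch is steps 15–20.

**Steps most likely to fail**

Step 1. The vinyl transfer from the chiral copper species may be too weakly face-selective, and C-alkylation of the magnesium enolate may be slow enough for proton transfer or O-alkylation to compete. Fallback, from 1 back to 5: a Hayashi–Miyaura reaction of 1 with potassium vinyltrifluoroborate ([Rh(cod)2]BF4 with a chiral bisphosphine or diene ligand, dioxane/H2O, heat) gives (3S)-3-ethenyl-2-methylcyclohexan-1-one F1. Thermodynamic silylation (Me3SiCl, NaI, Et3N, MeCN) gives the more substituted enol ether {[(3S)-3-ethenyl-2-methylcyclohex-1-en-1-yl]oxy}trimethylsilane F2. MeLi in THF releases lithium (3S)-3-ethenyl-2-methylcyclohex-1-en-1-olate F3, which is alkylated by 3 anti to the vinyl group to give 5. The enantio-determining step is then a rhodium carbometalation, and the alkylation uses a preformed lithium enolate.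

Step 12. Hydrogen delivery to C1 may be poorly face-selective, because the axial C2 methyl on the α-face competes with the syn-axial C4a methyl on the β-face; the exocyclic alkene may also migrate, or C5=C6 may be reduced. Fallback, from 15 back to 21, in which C1 is set before C2 becomes quaternary so that the α-face carries only hydrogens. Conjugate reduction of 15 without methylation (KBH(s-Bu)3, then NH4Cl) gives (2R,4aS,8aR)-2-{[(tert-butyldimethylsilyl)oxy]methyl}-4a,5-dimethyl-3,4,4a,7,8,8a-hexahydronaphthalen-1(2H)-one F4. Non-basic methylenation (Cp2TiMe2, toluene, 70 °C) gives tert-butyl{[(2S,4aS,8aS)-4a,5-dimethyl-1-methylidene-1,2,3,4,4a,7,8,8a-octahydronaphthalen-2-yl]methoxy}dimethylsilane F5. Hydrogenation (H2, PtO2) from the open α-face gives tert-butyldimethyl{[(1R,2S,4aS,8aS)-1,4a,5-trimethyl-1,2,3,4,4a,7,8,8a-octahydronaphthalen-2-yl]methoxy}silane F6. Bu4NF gives [(1R,2S,4aS,8aS)-1,4a,5-trimethyl-1,2,3,4,4a,7,8,8a-octahydronaphthalen-2-yl]methanol F7, and Dess–Martin oxidation gives (1R,4aS,8aS)-1,4a,5-trimethyl-1,2,3,4,4a,7,8,8a-octahydronaphthalene-2-carbaldehyde F8 (either C2 epimer). Methylation of its enolate (KOtBu, MeI, THF) anti to the axial C1 methyl gives 21.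

Step 24. The enolate may be protonated from the ester face, or C5′ may drift toward the thermodynamic epimer mixture under the reaction conditions; hydride may also attack the methoxy enone. Fallback, from 36 directly to 37: hydroxyl-directed homogeneous hydrogenation ([Rh(nbd)(dppb)]BF4, H2 under pressure, CH2Cl2). The catalyst is bound by the C1′ hydroxyl, so both hydrogens are delivered syn from the hydroxyl face to the exocyclic alkene without an enolate intermediate; no new compound is formed on the way.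

**Further compounds**

F1 | step 1 | (3S)-3-ethenyl-2-methylcyclohexan-1-one (C2 epimers) | CC1C(=O)CCC[C@H]1C=C
F2 | step 1 | {[(3S)-3-ethenyl-2-methylcyclohex-1-en-1-yl]oxy}trimethylsilane | CC1=C(O[Si](C)(C)C)CCC[C@H]1C=C
F3 | step 1 | lithium (3S)-3-ethenyl-2-methylcyclohex-1-en-1-olate | CC1=C(O[Li])CCC[C@H]1C=C
F4 | step 12 | (2R,4aS,8aR)-2-{[(tert-butyldimethylsilyl)oxy]methyl}-4a,5-dimethyl-3,4,4a,7,8,8a-hexahydronaphthalen-1(2H)-one | CC(C)(C)[Si](C)(C)OC[C@H]1CC[C@]2(C)C(C)=CCC[C@H]2C1=O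
F5 | step 12 | tert-butyl{[(2S,4aS,8aS)-4a,5-dimethyl-1-methylidene-1,2,3,4,4a,7,8,8a-octahydronaphthalen-2-yl]methoxy}dimethylsilane | CC(C)(C)[Si](C)(C)OC[C@H]1CC[C@]2(C)C(C)=CCC[C@H]2C1=C
F6 | step 12 | tert-butyldimethyl{[(1R,2S,4aS,8aS)-1,4a,5-trimethyl-1,2,3,4,4a,7,8,8a-octahydronaphthalen-2-yl]methoxy}silane | CC(C)(C)[Si](C)(C)OC[C@H]1CC[C@]2(C)C(C)=CCC[C@H]2[C@H]1C
F7 | step 12 | [(1R,2S,4aS,8aS)-1,4a,5-trimethyl-1,2,3,4,4a,7,8,8a-octahydronaphthalen-2-yl]methanol | OC[C@H]1CC[C@]2(C)C(C)=CCC[C@H]2[C@H]1C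
F8 | step 12 | (1R,4aS,8aS)-1,4a,5-trimethyl-1,2,3,4,4a,7,8,8a-octahydronaphthalene-2-carbaldehyde (either C2 epimer) | O=CC1CC[C@]2(C)C(C)=CCC[C@H]2[C@H]1C
F0 | step 24 | none | none
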